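In a one-step world the left-handed substrate meets coupling partner and nothing else, and a first-order loss multiplies the fraction left, so I reckoned with that fraction.

| setting | oak | flask |
|---|---|---|
| left-handed substrate | 0.075 M | 0.050 M |
| right-handed substrate | 0.075 M | 0.050 M |
| solid reagent | 3 equiv | 3.00 equiv |
| racemization catalyst | 5 mol% | 5 mol% |
| remark | run made earlier |  |
| time |  | 50 min |

- oak (time / min: left-handed product / %, right-handed product / %, left-handed substrate / %): 2.50: 0.4, 0.3, 49.7; 5.00: 0.3, 0, 48.1; 8.00: 5.2, 0, 47.3; 10.0: 6.2, 0.1, 46.8; 12.0: 7.1, 0.9, 46.1; 15.0: 10.5, 0, 41.2

(readings scatter by 1 percentage point)

- coupling partner is single-handed; left-handed substrate and right-handed substrate are mirror images of each other, charged as a racemate, each of them at the stated concentration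
- as a solid, counted per litre of solution: solid reagent
- the analysis behind the earlier runs scatters by 1 percentage point, standard deviation
- reactions considered so far: coupling partner <-> dormant form; coupling partner + left-handed substrate -> left-handed product; solid reagent <-> coupling partner; left-handed substrate + racemization catalyst <-> right-handed substrate + racemization catalyst; coupling partner + right-handed substrate -> right-handed product
- at the start none of the solid reagent is in solution
- an excess is below zero if the other one leads
- no earlier run changes the charge of racemization catalyst; that part of a forecast is a guess
- the handed part of coupling partner does not stay in what it makes, so the products of the two hands are mirror images too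

- excess of left-handed product over right-handed product in the product at 2.5 min
- excess of left-handed product over right-handed product in the product at 50 min
- part of the left-handed substrate and right-handed substrate charged together that has reacted at 50 min

I took the left-handed substrate of the oak run from 8.00 min to 15.0 min, past the lag, as a pseudo-first-order loss:

κ = ln(first reading / last reading) / elapsed time = 0.0197 min⁻¹

The oak run already held racemization catalyst, so taking κ as the coupling's own rate, with no refilling in those minutes, was my assumption; carrying this reading to the flask was another, and its scatter is large. Over the flask's time it gives the one-step fraction left 37.3%, the share of left-handed substrate surviving if nothing refills it: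

f = exp(−κt); pair reacted = (1 − f)/2 = 31.3%

Then I added racemization. Taken as fast, it keeps the hands equal, so the pair loses at κ/2:

pair left = √f = 61.1%; pair reacted = 38.9%

I committed to the upper figure. Last I added right-handed coupling. The summed oak readings gave me an excess of 91.6%, but the largest right-handed reading was 0.9% against a scatter of 1 percentage point.

The forecast gave 90%, 87% and 34%, holding that “Substrate imbalance therefore stays small”; its conversion is lower than mine.

The flask gave 97.8%, 97.5% and 39.0%, so the early excess stood higher than the forecast's early figure.

    coupling partner ⇌ dormant form (K = 4.20, k = 3.30 × 10⁻⁴ s⁻¹)
    coupling partner + left-handed substrate → left-handed product (k = 0.0270 M⁻¹ s⁻¹)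
    solid reagent ⇌ coupling partner, rate k3*(cs3 - [coupling partner]) while solid is left; crystals form when [coupling partner] > cs3 (solubility = 29.0 mM, k = 0.00140 s⁻¹)
    left-handed substrate + racemization catalyst ⇌ right-handed substrate + racemization catalyst, rate k4*[racemization catalyst]*[left-handed substrate] forward; the back reaction follows from the equilibrium constant (k = 0.400 M⁻¹ s⁻¹)
    coupling partner + right-handed substrate → right-handed product (k = 3.00 × 10⁻⁴ M⁻¹ s⁻¹)

In the flask, left-handed coupling ran while solid reagent was still there, 55.4% of its charge at 50.0 min, and racemization ran beside it with a relaxation half-life of 5.78 min, shorter than the time. The flask kept 55% of its left-handed substrate, more than my one-step estimate f of 37.3%, and the neighbour with 1.2 mol% of racemization catalyst kept 45%, also more than that estimate, beside 82% of its right-handed substrate.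

The readings were generated by integration on assumed constants; the scatter is artificial.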